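Time does little in the earlier closed runs after the first reading. The east run shows 21.5% target at 8.00 min and 21.9% at 50.0 min, a drift inside the scatter of 0.5 percentage points, while substrate stays beside the target. The question is therefore where each flask stops.

| flask | substrate | coupling partner | catalyst | remark | time |
|---|---|---|---|---|---|
| east | 0.50 M | 1.5 equiv | 5 mol% | run made earlier |  |
| south-east | 0.34 M | 1.5 equiv | 5 mol% | run made earlier |  |
| south-west | 0.75 M | 1.5 equiv | 5 mol% | run made earlier |  |
| north | 0.50 M | 1.5 equiv | 2.5 mol% | run made earlier |  |
| cedar | 0.50 M (fed, over 40.0 min) | 1.50 equiv | 5 mol% | all but substrate at the start; substrate goes in evenly over 40.0 min, the run ends at 50 min | 50 min |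
| oak | 0.50 M | 1.50 equiv | 5 mol% | one stirred flow tank at steady state, fed with the mixture as stated, mean residence time 50 min |  |
| elm | 0.50 M | 1.50 equiv | 5 mol% | everything together in a closed stirred flask, run for 50 min | 50 min |
| alder | 0.50 M | 1.50 equiv (fed, over 40.0 min) | 5 mol% | all but coupling partner at the start; coupling partner goes in evenly over 40.0 min, the run ends at 50 min | 50 min |

- east (time / min: target / %, substrate / %): 8.00: 21.5, 78.4; 15.0: 21.7, 78.5; 20.0: 21.9, 77.4; 30.0: 20.8, 77.5; 40.0: 21.7, 77.9; 50.0: 21.9, 78.5
- south-east (time / min: target / %, substrate / %): 4.00: 15.8, 82.4; 8.00: 16.1, 82.5; 12.0: 17.1, 83.5; 15.0: 16.5, 83.5; 20.0: 16.6, 82.9; 25.0: 16.9, 82.8; 30.0: 16.7, 83.5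
- south-west (time / min: target / %, substrate / %): 4.00: 27.9, 71.3; 8.00: 29.0, 71.9; 12.0: 28.1, 71.0; 15.0: 28.1, 71.8; 20.0: 28.6, 71.4; 25.0: 27.5, 71.3; 30.0: 28.4, 71.5
- north (time / min: target / %, substrate / %): 6.00: 22.2, 78.1; 12.0: 21.8, 78.6; 20.0: 21.6, 77.7; 25.0: 21.5, 78.0; 30.0: 21.3, 78.2

(each reading ± 0.5 percentage points)

- the set-up with the highest amount of target at the outlet or at the end, in percent of the substrate put in ("none" if the first two lie within 2 percentage points) (cedar / oak / elm / alder / none)
- amount of target at the outlet or at the end, in percent of the substrate put in, cedar
- amount of target at the outlet or at the end, in percent of the substrate put in, oak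
- amount of target at the outlet or at the end, in percent of the substrate put in, elm
- amount of target at the outlet or at the end, in percent of the substrate put in, alder

- the stated concentrations are those of everything mixed, before any reaction; amounts are the same in each set-up
- what may be going on: substrate + coupling partner + catalyst <-> target + catalyst
- the feed brings no volume worth counting
- the earlier runs were made in a closed, stirred flask

Strength separates the neighbouring flasks. East, at 0.50 M, averages 21.6% of its charge as target. South-east, the same recipe at 0.34 M, averages 16.5%, and south-west, at 0.75 M, averages 28.2%.

Take the fraction turned to target and divide it by the fraction of substrate left, by the equivalents of coupling partner left, and by the substrate strength. East then reads 0.429 M⁻¹, south-east 0.436 M⁻¹ and south-west 0.431 M⁻¹. Their mean, 0.432 M⁻¹, is taken as the plateau constant, the field's equilibrium constant, and it is a reading that carries the scatter of the runs. South-east stops lower than east because it is more dilute: forming target takes substrate and coupling partner together, whereas the way back starts from target. North, with half the catalyst of east, averages 21.7%, about the same as east, so the loading leaves the plateau where it stands.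

Elm is east's charge in a closed flask, and the fraction that satisfies the constant at that charge is 21.7%. Cedar and alder hold the same charge at the end, and 10.0 min remain after feeding, longer than the 6.00 min by which north stood on its plateau, so both are reckoned at that fraction too. Oak's residence time of 50 min is longer than that same 6.00 min, so oak is reckoned slightly below it. The four then lie within 2 points, and none leads.

The forecast gives 21.7% for cedar, 21.5% for oak, 21.7% for elm, 21.7% for alder and none as best, on the ground that “these runs show equilibrium rather than rate”.

Cedar ends at 21.8%, oak at 21.6%, elm at 21.8% and alder at 21.8%, so the best set-up is none. The equations are: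

    substrate + coupling partner + catalyst ⇌ target + catalyst, rate k1*[substrate]*[coupling partner]*[catalyst] forward; the back reaction follows from the equilibrium constant (K = 0.436 M⁻¹, k = 0.370 M⁻² s⁻¹)

Left until 500 min, elm stands at 21.8%. With coupling partner raised to 1.95 equiv, the plateau constant puts the target in elm at 26.7%, which is 5 points above the reckoned elm, and elm itself at that amount has moved by 5 percentage points.

The numbers in the tables are calculated from invented constants; noise was put on by code.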